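## Retrosynthetic overview

1. Plakortolide F ⇒ saturation of a C8=C9 alkene with diimide ⇒ cross-metathesis of a C6-allyl bicyclic peroxylactone with 4-(oct-7-enyl)phenol, itself made in one hydroboration/Suzuki step.
2. C6–C7 bond ⇒ axial Hosomi–Sakurai allylation of the bicyclic peroxycarbenium ion released from a C6-methoxy peroxyketal. C4 and C3 steer C6.
3. Key step: both rings form from one acyclic (S)-γ-hydroxy dienoate in one flask. Selective ozonolysis in MeOH gives a hydroperoxy ketal, a peroxy-Michael addition closes ring A (the 1,2-dioxane) first, and lactonisation closes ring B (the γ-lactone) second. C3 follows from C4.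
4. Dienoate ⇒ semi-reduction/Wittig of an (S)-α-hydroxy ester ⇒ catalytic asymmetric pyruvate/isobutylene carbonyl-ene reaction, the only external source of chirality (C4).

Assumption: plakortolide numbering is used (C1 lactone C=O, C2 CH2, C3 CH–OO, C4 C(CH3)–O, C5 CH2, C6 C(CH3)(chain)–OO). The given SMILES reads 3S,4S,6R, with H-3, CH3-4 and CH3-6 on one face and the lactone and side chain on the other. Bicyclic compounds carry chain names in which the γ-lactone joins C1 to O–C4 and the peroxide bridge joins C3 to C6.

## Route

**Step 1**
Reactants: 1 methyl pyruvate; 2 isobutylene (2-methylpropene)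
Product: 3 methyl (S)-2-hydroxy-2,4-dimethylpent-4-enoate
Conditions: [Cu((S,S)-t-Bu-box)](SbF6)2 (10 mol %), 2 (5 equiv), CH2Cl2, 40 °C, sealed vessel, 48 h
Reagents that add atoms: none
Why: Catalytic asymmetric carbonyl-ene reaction in which the pyruvate chelates the square-planar divalent copper bis(oxazoline) complex through both carbonyl oxygens, the tert-butyl groups block the Re face of the ketone, and isobutylene adds to the Si face through a six-membered ene transition state, which sets C4 as S with the high ee known for 1,1-disubstituted alkenes.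

**Step 2**
Reactants: 3 methyl (S)-2-hydroxy-2,4-dimethylpent-4-enoate; 4 ethyl (triphenylphosphoranylidene)acetate
Product: 6 ethyl (2E,4S)-4-hydroxy-4,6-dimethylhepta-2,6-dienoate, via hydroxy aldehyde 5 (not isolated)
Conditions: i-Bu2AlH (2.2 equiv), CH2Cl2, −78 °C, 1 h; then 4 (1.5 equiv), −78 °C to rt; aq. potassium sodium tartrate work-up
Reagents that add atoms: none
Why: Tandem ester semi-reduction/Wittig olefination in which the first hydride equivalent turns the tertiary OH into an aluminium alkoxide whose chelation holds the reduction at the aldehyde level at −78 °C, aldehyde 5 is trapped on warming by the stabilised ylide with high E selectivity, and C4 has no α-hydrogen and so cannot epimerise.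

**Step 3 (key step)**
Reactants: 6 ethyl (2E,4S)-4-hydroxy-4,6-dimethylhepta-2,6-dienoate
Product: 10 (3S,4S)-3,6-epidioxy-6-methoxy-4-methylheptan-4-olide (cis-fused dioxane/γ-lactone; C6 epimers), via ketone O-oxide 7 (not isolated), via hydroperoxy ketal 8 (not isolated), via dioxane hydroxy ester 9 (not isolated)
Conditions: O3/O2 to the Sudan Red 7B end point, CH2Cl2/MeOH 3:1, −78 °C; N2 purge, solvent exchange at 0 °C to CF3CH2OH; Et2NH (0.3 equiv), rt, 12 h; then PPTS (0.4 equiv), rt, 6 h; one flask throughout
Reagents that add atoms: ozone, [O-][O+]=O; methanol, CO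
Why: Proposed new method: the electron-rich 1,1-disubstituted alkene is ozonised far faster than the enoate and cleaves to the more substituted ketone O-oxide 7, which methanol traps as hydroperoxy ketal 8 (Criegee ozonolysis in a participating solvent), the amine then triggers a reversible 6-exo-trig intramolecular peroxy-Michael addition through a chair with CH3-4 and the new CH2CO2Et equatorial and OH-4 axial to close ring A (9), and only this C3 epimer holds ester and OH cis, so irreversible lactonisation closes ring B and drains the equilibrium, setting C3 as S from C4; the closest known chemistry is the ozonolysis or perhydrolysis/amine-catalysed peroxy-Michael route to 3-methoxy-1,2-dioxane-6-acetates, extended here by a terminating lactonisation on an unprotected γ-hydroxy enoate.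

**Step 4**
Reactants: 10 (3S,4S)-3,6-epidioxy-6-methoxy-4-methylheptan-4-olide; 11 allyltrimethylsilane
Product: 13 (3S,4S,6R)-3,6-epidioxy-4,6-dimethylnon-8-en-4-olide, via peroxycarbenium ion 12 (not isolated)
Conditions: 11 (3 equiv), Me3SiOTf (0.2 equiv), CH2Cl2, −78 to −40 °C
Reagents that add atoms: none
Why: Proposed new method: Me3SiOTf removes the more basic exocyclic methoxy group from either C6 epimer to give the same peroxycarbenium ion 12, whose preferred half-chair places CH3-4 and C2 pseudoequatorial and the lactone oxygen on C4 pseudoaxial, and stereoelectronically favoured axial attack of the allylsilane through a chair-like transition state (Hosomi–Sakurai reaction; six-membered oxocarbenium model: 1,3-trans to alkyl, 1,3-cis to oxygen, 1,4-cis to alkyl) delivers the allyl group to the lactone face, anti to CH3-4, which sets C6 as R; the closest known reactions are Lewis-acid allylations of acyclic monoperoxy ketals and of 3-alkoxy-1,2-dioxolanes through peroxycarbenium ions.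

**Step 5**
Reactants: 14 octa-1,7-diene; 15 9-borabicyclo[3.3.1]nonane (9-BBN); 16 4-iodophenol
Product: 18 4-(oct-7-en-1-yl)phenol, via B-(oct-7-en-1-yl)-9-BBN 17 (not isolated)
Conditions: 14 (4 equiv), 15 (1 equiv), THF, 0 °C to rt; then 16 (0.9 equiv), PdCl2(dppf) (3 mol %), aq. NaOH (3 M, 3 equiv), THF, 65 °C
Reagents that add atoms: none
Why: Hydroboration followed by B-alkyl Suzuki–Miyaura coupling, in which 9-BBN adds anti-Markovnikov to one terminal alkene (excess diene suppresses double addition), the hydroxide-activated borane 17 passes its primary alkyl group to the arylpalladium iodide formed from zerovalent palladium, the phenoxide is a spectator so no protecting group is needed, and no stereocenter is formed.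

**Step 6**
Reactants: 13 (3S,4S,6R)-3,6-epidioxy-4,6-dimethylnon-8-en-4-olide; 18 4-(oct-7-en-1-yl)phenol
Product: 19 (3S,4S,6R,8E)-3,6-epidioxy-15-(4-hydroxyphenyl)-4,6-dimethylpentadec-8-en-4-olide (E major; some Z)
Conditions: 18 (3 equiv), second-generation Grubbs catalyst RuCl2(=CHPh)(PCy3)(H2IMes) (5 mol %), CH2Cl2, 40 °C
Reagents that add atoms: none
Why: Olefin cross-metathesis of two terminal alkenes, driven by gas evolution and by the excess of cheap 18, in which the ruthenium carbene tolerates dialkyl peroxides, lactones and free phenols, the E/Z ratio does not matter because the alkene is saturated next, and no stereocenter is touched.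

**Step 7**
Reactants: 19 (3S,4S,6R,8E)-3,6-epidioxy-15-(4-hydroxyphenyl)-4,6-dimethylpentadec-8-en-4-olide
Product: 20 plakortolide F
Conditions: KO2CN=NCO2K (20 equiv), AcOH (40 equiv), MeOH/CH2Cl2, 0 °C to rt
Reagents that add atoms: none
Why: Diimide reduction, a concerted metal-free syn transfer of two hydrogens to the C=C bond that leaves the O–O bond intact (catalytic hydrogenation would cleave it), run in a mildly acidic medium that avoids base-induced retro-Michael or Kornblum–DeLaMare opening, so C3, C4 and C6 stay as set.

Stereocenters:
- C4 (S) is set in step 1 by catalyst control.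
- C3 (S) is set in step 3, from C4, by the cis-lactone constraint.
- C6 (R) is set in step 4, from C4 and C3, by axial attack on 12.
- None of the three is touched afterwards.

## Compound list

1 | methyl pyruvate | CC(=O)C(=O)OC | starting material
2 | isobutylene (2-methylpropene) | CC(C)=C | starting material
3 | methyl (S)-2-hydroxy-2,4-dimethylpent-4-enoate | C=C(C)C[C@](C(=O)OC)(C)O | intermediate
4 | ethyl (triphenylphosphoranylidene)acetate | CCOC(=O)C=P(c1ccccc1)(c1ccccc1)c1ccccc1 | starting material
5 | (S)-2-hydroxy-2,4-dimethylpent-4-enal (not isolated) | C=C(C)C[C@](C=O)(C)O | intermediate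
6 | ethyl (2E,4S)-4-hydroxy-4,6-dimethylhepta-2,6-dienoate | C=C(C)C[C@](/C=C/C(=O)OCC)(C)O | intermediate
7 | ethyl (2E,4S)-4-hydroxy-4-methyl-6-oxohept-2-enoate O-oxide (ketone O-oxide at C6, not isolated) | CC(=[O+][O-])C[C@](/C=C/C(=O)OCC)(C)O | intermediate
8 | ethyl (2E,4S)-6-hydroperoxy-4-hydroxy-6-methoxy-4-methylhept-2-enoate (C6 epimers, not isolated) | COC(C)(OO)C[C@](/C=C/C(=O)OCC)(C)O | intermediate
9 | ethyl 2-[(3S,4S)-4-hydroxy-6-methoxy-4,6-dimethyl-1,2-dioxan-3-yl]acetate (C6 epimers, not isolated) | COC1(C)C[C@](C)(O)[C@H](CC(=O)OCC)OO1 | intermediate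
10 | (3S,4S)-3,6-epidioxy-6-methoxy-4-methylheptan-4-olide (cis-fused; C6 left undefined on purpose) | COC1(C)C[C@]2(C)OC(=O)C[C@@H]2OO1 | intermediate
11 | allyltrimethylsilane | C=CC[Si](C)(C)C | starting material
12 | bicyclic peroxycarbenium ion (10 minus methoxide, O=C6 cation, not isolated) | CC1=[O+]O[C@H]2CC(=O)O[C@@]2(C)C1 | intermediate
13 | (3S,4S,6R)-3,6-epidioxy-4,6-dimethylnon-8-en-4-olide | C[C@@]1(CC=C)C[C@]2(C)OC(=O)C[C@@H]2OO1 | intermediate
14 | octa-1,7-diene | C=CCCCCC=C | starting material
15 | 9-borabicyclo[3.3.1]nonane (9-BBN) | B1C2CCCC1CCC2 | starting material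
16 | 4-iodophenol | Oc1ccc(I)cc1 | starting material
17 | B-(oct-7-en-1-yl)-9-BBN (not isolated) | C=CCCCCCCB1C2CCCC1CCC2 | intermediate
18 | 4-(oct-7-en-1-yl)phenol | C=CCCCCCCc1ccc(O)cc1 | intermediate
19 | (3S,4S,6R,8E)-3,6-epidioxy-15-(4-hydroxyphenyl)-4,6-dimethylpentadec-8-en-4-olide | C[C@@]1(C/C=C/CCCCCCc2ccc(O)cc2)C[C@]2(C)OC(=O)C[C@@H]2OO1 | intermediate
20 | plakortolide F, (3S,4S,6R)-3,6-epidioxy-15-(4-hydroxyphenyl)-4,6-dimethylpentadecan-4-olide | C[C@@]1(CCCCCCCCCc2ccc(O)cc2)C[C@]2(C)OC(=O)C[C@@H]2OO1 | target

## Step count and risks

Total steps: 7. Longest linear sequence: 6 (steps 1, 2, 3, 4, 6, 7).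

**Step 4.** The risks are loss of a proton or fragmentation of cation 12 before the weakly nucleophilic allylsilane captures it, and an untested facial ratio. The fallback sets out from 10 and comes back at 13. Cation 12 is intercepted instead by the far more nucleophilic enol silane (vinyloxy)trimethylsilane. This is a Mukaiyama-type addition along the same axial trajectory. It gives (3S,4S,6S)-3,6-epidioxy-4,6-dimethyl-8-oxooctan-4-olide F1, which has the same spatial arrangement at C6; only the descriptor changes with the priorities. The aldehyde is then methylenated with salt-free Ph3P=CH2 in THF at −78 °C to give 13.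

**Step 3.** The risks are over-ozonolysis of the enoate, slow Michael closure on the flexible E-enoate, and incomplete lactonisation. The fallback sets out from 6 and comes back at 10, closing the rings one at a time in the reverse order.
- Irradiation (300 nm, MeCN) turns the E-enoate into the Z-enoate, which lactonises at once to (S)-5-methyl-5-(2-methylallyl)furan-2(5H)-one F2, so ring B forms first.
- Ozonolysis in CH2Cl2/MeOH gives (5S)-5-(2-hydroperoxy-2-methoxypropyl)-5-methylfuran-2(5H)-one F3, which is isolated.
- Et2NH in CF3CH2OH closes ring A onto the locked, more electrophilic butenolide. The tether can reach only the face cis to C5, so this gives 10.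

**Step 2.** The risks are over-reduction to the diol and self-condensation of the free α-hydroxy aldehyde. The fallback sets out from 3 and comes back at 6. Full reduction with LiAlH4 gives (S)-2,4-dimethylpent-4-ene-1,2-diol F4. Only its primary alcohol is oxidised by TEMPO/PhI(OAc)2, and this is done in the presence of ylide 4 (tandem oxidation/Wittig). Aldehyde 5 is therefore trapped as it forms and gives 6.

## Further compounds

F1 | step 4 | (3S,4S,6S)-3,6-epidioxy-4,6-dimethyl-8-oxooctan-4-olide | C[C@@]1(CC=O)C[C@]2(C)OC(=O)C[C@@H]2OO1
F2 | step 3 | (S)-5-methyl-5-(2-methylallyl)furan-2(5H)-one | C=C(C)C[C@]1(C)OC(=O)C=C1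
F3 | step 3 | (5S)-5-(2-hydroperoxy-2-methoxypropyl)-5-methylfuran-2(5H)-one | COC(C)(OO)C[C@]1(C)OC(=O)C=C1
F4 | step 2 | (S)-2,4-dimethylpent-4-ene-1,2-diol | C=C(C)C[C@](CO)(C)O
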